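## Retrosynthetic overview

1. Target 20 ⇐ desilylation and Wittig methylenation of tricyclic ketone 18, which has C14=O in place of C14=CH2.
2. 18 ⇐ type 2 intramolecular [4+3] cycloaddition of the 2-oxidoallyl cation from chloroketone 16 with its own 2-alkylbutadiene, forming C1–C15 and C12–C13. Enabling feature: ring C (C1, C10–C15) is a cyclohept-4-ene whose C14 carries =CH2, a latent ketone between C1–H and C13H2. Its alkene carbon C10 is joined through C9–C8 to the ring A sp2 carbon C7, next to C2, which holds C1. Ring B (C1, C2, C7, C8, C9, C10, C15) is therefore the tether ring of a diene linked through its 2-position.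
3. 16 ⇐ α-chlorination of methyl ketone 14 ⇐ Saucy–Marbet Claisen rearrangement of tertiary allylic alcohol 12 (sets C2 and the C6=C7 alkene) ⇐ MeLi addition to enone 11 ⇐ Negishi coupling of iodoenone 7 with dienyl zinc reagent 10.
4. Ring A (4 → 7) ⇐ organocatalytic Michael/aldol annulation of (S)-citronellal with methyl vinyl ketone, which sets C3 beside the purchased side-chain centre, followed by SeO2 oxidation to the (E)-allylic alcohol.
5. Ring order: A (steps 1–2); then C and B together in step 11, ring B being completed in this last ring-forming event.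

Key step: step 11

Remark (assumption): (S)-citronellal of high enantiomeric purity is taken as the commercial source of the side-chain stereocentre.

Locants: tricyclic compounds are numbered as tricyclo[8.4.1.0(2,7)]pentadecanes. C1 is the bridgehead CH, C2–C7 are ring A, C8 and C9 the CH2CH2 unit, C10 the bridgehead alkene carbon, C11–C14 the rest of ring C, and C15 the one-carbon bridge.

Abbreviation: SC = (2S,5E)-7-{[tert-butyl(diphenyl)silyl]oxy}-6-methylhept-5-en-2-yl.

## Route

Step 1
Reactants: 1 (S)-citronellal; 2 methyl vinyl ketone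
Product: 3 (2S,3S)-3,7-dimethyl-2-(3-oxobutyl)oct-6-enal
Conditions: (S)-2-[methoxy(diphenyl)methyl]pyrrolidine (5 mol%), ethyl 3,4-dihydroxybenzoate (20 mol%), neat, 4 °C
Reagents that add atoms: none
Why: Enamine-catalysed Michael addition of the aldehyde to the enone; the (S)-catalyst blocks one face of the E-enamine, so the new α-stereocentre should form as (2S) under catalyst control next to the purchased (3S) centre.

Step 2
Reactants: 3 (2S,3S)-3,7-dimethyl-2-(3-oxobutyl)oct-6-enal
Product: 4 (4S)-4-[(2S)-6-methylhept-5-en-2-yl]cyclohex-2-en-1-one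
Conditions: LiOH, i-PrOH, rt
Reagents that add atoms: none
Why: Intramolecular aldol condensation of the methyl ketone onto the aldehyde (second half of a Robinson-type annulation) under mild base should give the 4-substituted cyclohexenone without epimerising the γ-stereocentre.

Step 3
Reactants: 4 (4S)-4-[(2S)-6-methylhept-5-en-2-yl]cyclohex-2-en-1-one
Product: 5 (4S)-4-[(2S,5E)-7-hydroxy-6-methylhept-5-en-2-yl]cyclohex-2-en-1-one
Conditions: SeO2 (0.3 equiv), t-BuOOH, salicylic acid (cat.), CH2Cl2, rt
Reagents that add atoms: tert-butyl hydroperoxide, CC(C)(C)OO (oxygen delivered through catalytic selenium dioxide, O=[Se]=O)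
Why: Catalytic SeO2/t-BuOOH allylic oxidation (ene reaction then [2,3]-shift) is selective for the (E)-methyl group of the electron-rich trisubstituted alkene and leaves the electron-poor enone alone, which fixes the (E)-allylic alcohol of the target.

Step 4
Reactants: 5 (4S)-4-[(2S,5E)-7-hydroxy-6-methylhept-5-en-2-yl]cyclohex-2-en-1-one
Product: 6 (4S)-4-(SC)cyclohex-2-en-1-one
Conditions: TBDPSCl, imidazole, DMF, rt
Reagents that add atoms: tert-butyl(chloro)diphenylsilane, CC(C)(C)[Si](Cl)(c1ccccc1)c1ccccc1
Why: Standard silylation of the primary allylic alcohol; the TBDPS ether should survive organometallics, base, heat and fluoroalcohol and is removed last.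

Step 5
Reactants: 6 (4S)-4-(SC)cyclohex-2-en-1-one
Product: 7 (4S)-2-iodo-4-(SC)cyclohex-2-en-1-one
Conditions: I2, pyridine, CH2Cl2, 0 °C → rt
Reagents that add atoms: iodine, II
Why: α-Iodination of the enone by pyridine-assisted addition–elimination (Baylis–Hillman-type activation) gives the vinyl iodide needed for cross-coupling.

Step 6
Reactants: 8 4-bromobut-1-yne
Product: 9 5-bromo-3-methylidenepent-1-ene
Conditions: ethylene (1 atm), second-generation Grubbs catalyst RuCl2(=CHPh)(PCy3)(H2IMes) (5 mol%), CH2Cl2, rt
Reagents that add atoms: ethylene, C=C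
Why: Ruthenium-catalysed enyne cross-metathesis of a terminal alkyne with ethylene converts the alkyne into the 2-substituted buta-1,3-diene, and the alkyl bromide is inert.

Step 7
Reactants: 9 5-bromo-3-methylidenepent-1-ene; 7 (4S)-2-iodo-4-(SC)cyclohex-2-en-1-one
Product: 11 (4S)-2-(3-methylidenepent-4-en-1-yl)-4-(SC)cyclohex-2-en-1-one, via alkylzinc bromide 10 (not isolated)
Conditions: 9, Zn dust, I2 (5 mol%), DMA, 70 °C; then 7, Pd2(dba)3 (2.5 mol%), P(2-furyl)3 (10 mol%), THF–DMA, rt
Reagents that add atoms: none
Why: Negishi coupling: zinc insertion gives a primary alkylzinc bromide that tolerates ketone, silyl ether and diene, and zerovalent palladium should couple it with the α-iodoenone faster than any conjugate addition.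

Step 8
Reactants: 11 (4S)-2-(3-methylidenepent-4-en-1-yl)-4-(SC)cyclohex-2-en-1-one
Product: 12 (1R,4S)-1-methyl-2-(3-methylidenepent-4-en-1-yl)-4-(SC)cyclohex-2-en-1-ol
Conditions: MeLi, Et2O, −78 °C; aqueous work-up
Reagents that add atoms: methyllithium, [Li]C
Why: 1,2-Addition of methyllithium to the enone; axial attack on the half-chair with the C4 substituent pseudo-equatorial should place OH trans to the side chain, i.e. (1R), and any epimer would be removed by chromatography.

Step 9
Reactants: 12 (1R,4S)-1-methyl-2-(3-methylidenepent-4-en-1-yl)-4-(SC)cyclohex-2-en-1-ol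
Product: 14 1-[(1S,6S)-3-methyl-2-(3-methylidenepent-4-en-1-yl)-6-(SC)cyclohex-2-en-1-yl]propan-2-one, via isopropenyl ether 13 (not isolated)
Conditions: 2-methoxypropene (excess), EtCO2H (cat.), toluene, sealed tube, 120 °C
Reagents that add atoms: 2-methoxypropene, COC(C)=C
Why: Saucy–Marbet (ketal) Claisen rearrangement: acid-catalysed exchange gives the allyl isopropenyl ether 13, whose suprafacial [3,3] shift carries the configuration of the carbinol carbon to the ring CH (acetonyl group trans to the neighbouring side chain) and moves the alkene into the tetrasubstituted position.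

Step 10
Reactants: 14 1-[(1S,6S)-3-methyl-2-(3-methylidenepent-4-en-1-yl)-6-(SC)cyclohex-2-en-1-yl]propan-2-one
Product: 16 1-chloro-3-[(1S,6S)-3-methyl-2-(3-methylidenepent-4-en-1-yl)-6-(SC)cyclohex-2-en-1-yl]propan-2-one, via lithium enolate 15 (not isolated)
Conditions: LiN(iPr)2, THF, −78 °C; then TsCl, −78 °C → rt
Reagents that add atoms: 4-methylbenzenesulfonyl chloride, Cc1ccc(cc1)S(Cl)(=O)=O
Why: Kinetic deprotonation at the methyl group and chlorine transfer from the sulfonyl chloride to the lithium enolate give the α-chloroketone; the regiochemistry is not critical because either α-chloro isomer would ionise to the same oxyallyl cation.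

Step 11
Reactants: 16 1-chloro-3-[(1S,6S)-3-methyl-2-(3-methylidenepent-4-en-1-yl)-6-(SC)cyclohex-2-en-1-yl]propan-2-one
Product: 18 (1S,2R,3S)-6-methyl-3-(SC)tricyclo[8.4.1.0(2,7)]pentadeca-6,10-dien-14-one, via oxyallyl cation 17 (not isolated)
Conditions: i-Pr2NEt (3 equiv), (CF3)2CHOH–CF3CH2OH 1:1, 0.005 M, slow addition of 16, 0 °C → rt
Reagents that add atoms: none
Why: Proposed new method: a type 2 intramolecular [4+3] cycloaddition, in which a 2-oxidoallyl cation is trapped by a butadiene tethered through its 2-position, is not established; the closest known reactions are the terminus-tethered intramolecular [4+3] cycloaddition of oxyallyl cations generated from α-haloketones with amine base in fluoroalcohols, the type 2 intramolecular Diels–Alder reaction and the type 2 [5+2] cycloaddition of oxidopyrylium ylides, all of which tolerate the bridgehead alkene that results. Mechanistically, the amine enolises 16 toward the ring-bearing CH2, chloride ionises in the strongly ionising solvent, and cation 17 combines with the s-cis diene in a concerted but asynchronous 4C+3C event. Ring B is closed by the bond from the substituted cation terminus (C1) to the diene CH2 that becomes the C15 bridge, a seven-membered closure that is exo to the allyl cation and endo to the diene C=C, while ring C is closed by the second bond from the unsubstituted terminus (C13) to the far diene terminus (C12), which completes the cyclohept-4-enone and leaves the C10=C11 bridgehead alkene. The one new stereocentre, C1, is controlled by C2: allylic 1,3-strain keeps the C2–H bond in the plane of the cation, so C7 with the diene arm sits on one face and C3 with the side chain on the other, and the diene can only be delivered to the face of C7, which corresponds to (1S). The step needs periselectivity for [4+3] over (3+2) closure, proton loss, Favorskii rearrangement or solvent capture, and the bridged 1,3-regiochemistry; the nucleophilic CH2 terminus and easy s-cis form of the 2-alkyldiene, the four-atom tether anchored on sp2 C7 (the alternative regiochemistry would place a trans alkene in an eight-membered ring), the hindered base, the weakly nucleophilic solvent and high dilution should secure them.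

Step 12
Reactants: 18 (1S,2R,3S)-6-methyl-3-(SC)tricyclo[8.4.1.0(2,7)]pentadeca-6,10-dien-14-one
Product: 19 (1S,2R,3S)-6-methyl-14-methylidene-3-(SC)tricyclo[8.4.1.0(2,7)]pentadeca-6,10-diene
Conditions: Ph3PCH3Br, KOtBu, THF, 0 → 50 °C
Reagents that add atoms: methylidenetriphenylphosphorane, C=P(c1ccccc1)(c1ccccc1)c1ccccc1 (made in the flask from methyltriphenylphosphonium bromide, C[P+](c1ccccc1)(c1ccccc1)c1ccccc1.[Br-])
Why: Wittig methylenation with the non-stabilised ylide should convert the bridged ketone into the exocyclic alkene; the C10=C11 alkene is not in conjugation with the ketone and cannot migrate.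

Step 13
Reactants: 19 (1S,2R,3S)-6-methyl-14-methylidene-3-(SC)tricyclo[8.4.1.0(2,7)]pentadeca-6,10-diene
Product: 20 (2E,6S)-2-methyl-6-[(1S,2R,3S)-6-methyl-14-methylidenetricyclo[8.4.1.0(2,7)]pentadeca-6,10-dien-3-yl]hept-2-en-1-ol
Conditions: Bu4NF, THF, rt
Reagents that add atoms: none
Why: Fluoride-mediated cleavage of the silyl ether should leave the three ring alkenes and the allylic alcohol geometry untouched.

## Compound list

1 | (S)-citronellal, (3S)-3,7-dimethyloct-6-enal | C[C@@H](CCC=C(C)C)CC=O | starting material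
2 | methyl vinyl ketone (but-3-en-2-one) | CC(=O)C=C | starting material
3 | (2S,3S)-3,7-dimethyl-2-(3-oxobutyl)oct-6-enal | CC(=O)CC[C@@H]([C@@H](C)CCC=C(C)C)C=O | intermediate
4 | (4S)-4-[(2S)-6-methylhept-5-en-2-yl]cyclohex-2-en-1-one | O=C1CC[C@@H]([C@@H](C)CCC=C(C)C)C=C1 | intermediate
5 | (4S)-4-[(2S,5E)-7-hydroxy-6-methylhept-5-en-2-yl]cyclohex-2-en-1-one | O=C1CC[C@@H]([C@@H](C)CC/C=C(\C)CO)C=C1 | intermediate
6 | (4S)-4-(SC)cyclohex-2-en-1-one (TBDPS ether of 5) | O=C1CC[C@@H]([C@@H](C)CC/C=C(\C)CO[Si](c2ccccc2)(c2ccccc2)C(C)(C)C)C=C1 | intermediate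
7 | (4S)-2-iodo-4-(SC)cyclohex-2-en-1-one | O=C1CC[C@@H]([C@@H](C)CC/C=C(\C)CO[Si](c2ccccc2)(c2ccccc2)C(C)(C)C)C=C1I | intermediate
8 | 4-bromobut-1-yne | C#CCCBr | starting material
9 | 5-bromo-3-methylidenepent-1-ene | C=CC(=C)CCBr | intermediate
10 | bromo(3-methylidenepent-4-en-1-yl)zinc | C=CC(=C)CC[Zn]Br | intermediate (not isolated)
11 | (4S)-2-(3-methylidenepent-4-en-1-yl)-4-(SC)cyclohex-2-en-1-one | O=C1CC[C@@H]([C@@H](C)CC/C=C(\C)CO[Si](c2ccccc2)(c2ccccc2)C(C)(C)C)C=C1CCC(=C)C=C | intermediate
12 | (1R,4S)-1-methyl-2-(3-methylidenepent-4-en-1-yl)-4-(SC)cyclohex-2-en-1-ol, OH trans to SC | C[C@@]1(O)CC[C@@H]([C@@H](C)CC/C=C(\C)CO[Si](c2ccccc2)(c2ccccc2)C(C)(C)C)C=C1CCC(=C)C=C | intermediate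
13 | isopropenyl (prop-1-en-2-yl) ether of 12 | C[C@@]1(OC(C)=C)CC[C@@H]([C@@H](C)CC/C=C(\C)CO[Si](c2ccccc2)(c2ccccc2)C(C)(C)C)C=C1CCC(=C)C=C | intermediate (not isolated)
14 | 1-[(1S,6S)-3-methyl-2-(3-methylidenepent-4-en-1-yl)-6-(SC)cyclohex-2-en-1-yl]propan-2-one, acetonyl trans to SC | C=CC(=C)CCC1=C(C)CC[C@@H]([C@@H](C)CC/C=C(\C)CO[Si](c2ccccc2)(c2ccccc2)C(C)(C)C)[C@@H]1CC(C)=O | intermediate
15 | terminal lithium enolate of 14 | C=CC(=C)CCC1=C(C)CC[C@@H]([C@@H](C)CC/C=C(\C)CO[Si](c2ccccc2)(c2ccccc2)C(C)(C)C)[C@@H]1CC(=C)O[Li] | intermediate (not isolated)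
16 | 1-chloro-3-[(1S,6S)-3-methyl-2-(3-methylidenepent-4-en-1-yl)-6-(SC)cyclohex-2-en-1-yl]propan-2-one | C=CC(=C)CCC1=C(C)CC[C@@H]([C@@H](C)CC/C=C(\C)CO[Si](c2ccccc2)(c2ccccc2)C(C)(C)C)[C@@H]1CC(=O)CCl | intermediate
17 | 2-oxidoallyl cation (zwitterion) derived from 16 | C=CC(=C)CCC1=C(C)CC[C@@H]([C@@H](C)CC/C=C(\C)CO[Si](c2ccccc2)(c2ccccc2)C(C)(C)C)[C@@H]1[CH+]C([O-])=C | intermediate (not isolated)
18 | (1S,2R,3S)-6-methyl-3-(SC)tricyclo[8.4.1.0(2,7)]pentadeca-6,10-dien-14-one | O=C1CCC=C2CCC3=C(C)CC[C@@H]([C@@H](C)CC/C=C(\C)CO[Si](c4ccccc4)(c4ccccc4)C(C)(C)C)[C@@H]3[C@@H]1C2 | intermediate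
19 | (1S,2R,3S)-6-methyl-14-methylidene-3-(SC)tricyclo[8.4.1.0(2,7)]pentadeca-6,10-diene | C=C1CCC=C2CCC3=C(C)CC[C@@H]([C@@H](C)CC/C=C(\C)CO[Si](c4ccccc4)(c4ccccc4)C(C)(C)C)[C@@H]3[C@@H]1C2 | intermediate
20 | (2E,6S)-2-methyl-6-[(1S,2R,3S)-6-methyl-14-methylidenetricyclo[8.4.1.0(2,7)]pentadeca-6,10-dien-3-yl]hept-2-en-1-ol | C=C1CCC=C2CCC3=C(C)CC[C@@H]([C@@H](C)CC/C=C(\C)CO)[C@@H]3[C@@H]1C2 | target

## Step count and risk

Total step count: 13. Longest linear sequence: 12 steps (steps 1–5 and 7–13, from (S)-citronellal); step 6 is a one-step side branch.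

Steps most likely to fail:

1. Step 11 (proposed new method). The cation may be intercepted before the second C–C bond forms: by solvent capture, Favorskii rearrangement, proton loss to an enone, closure to a five-membered (3+2) product, or attack by the tetrasubstituted ring A alkene. Cyclisation may also be too slow at the dilution needed.
 Fallback (known chemistry: type 2 intramolecular Diels–Alder reaction, then one-carbon ring expansion). It sets out from 12 and returns at 18.
 - O-Alkylation of 12 with Bu3SnCH2I (KH, THF) would give stannylmethyl ether F1.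
 - Tin–lithium exchange (n-BuLi, THF, −78 °C) would trigger a [2,3]-Wittig–Still rearrangement that places CH2OH on the same ring carbon and face as the Claisen step does, giving homoallylic alcohol F2.
 - Dess–Martin oxidation would give aldehyde F3.
 - Henry addition of nitromethane would give nitro alcohol F4, and dehydration (MsCl, Et3N) the (E)-nitroalkene F5.
 - Heating F5 in dilute toluene would bring about the type 2 intramolecular Diels–Alder reaction across the same four-atom tether. Ring B is again closed in this last ring-forming step, together with a cyclohexene in place of ring C, giving nitro cycloadduct F6.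
 - A Nef reaction (NaOMe, then buffered aqueous TiCl3) would give bridged cyclohexenone F7.
 - Homologation with diazomethane and BF3·OEt2, with migration of the less substituted allylic CH2, would insert the missing ring carbon and return to the route at 18.

2. Step 9. Acid-promoted ionisation and dehydration of the tertiary allylic alcohol (or of its ketal) may outrun the [3,3] shift, which is itself slowed because a tetrasubstituted alkene and a congested C–C bond are formed.
 Fallback (Carroll rearrangement under neutral, then basic conditions). It sets out from 12 and returns at 14.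
 - Acetoacetylation with 2,2,6-trimethyl-4H-1,3-dioxin-4-one (xylene, 140 °C) would give acetoacetate F8.
 - Its dianion (LiN(iPr)2, 2.2 equiv, THF, −78 °C → 65 °C) would rearrange to β-keto acid F9.
 - F9 would lose carbon dioxide on warming and rejoin the route at 14.

3. Step 8. Insufficient facial selectivity in the 1,2-addition (equatorial attack competing with axial attack) would, after the stereospecific Claisen step, erode the configuration at C2.
 Fallback (stereoconvergent cationic allylic substitution in place of stereospecific rearrangement). It sets out from 11 and returns at 14, bypassing step 9.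
 - The methyllithium adduct would be used as the unseparated mixture of 12 and its C1-epimeric alcohol F10.
 - The mixture would be ionised with Bi(OTf)3 (cat.) in CH2Cl2–MeNO2 at −40 °C in the presence of excess 2-(trimethylsilyloxy)propene.
 - The common cyclohexenyl cation should be attacked at its secondary terminus anti to the neighbouring side chain, so both epimers would converge on 14.

## Further compounds

F1 | step 11 | tributylstannylmethyl ether of 12 | C[C@@]1(OC[Sn](CCCC)(CCCC)CCCC)CC[C@@H]([C@@H](C)CC/C=C(\C)CO[Si](c2ccccc2)(c2ccccc2)C(C)(C)C)C=C1CCC(=C)C=C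
F2 | step 11 | [(1S,6S)-3-methyl-2-(3-methylidenepent-4-en-1-yl)-6-(SC)cyclohex-2-en-1-yl]methanol | C=CC(=C)CCC1=C(C)CC[C@@H]([C@@H](C)CC/C=C(\C)CO[Si](c2ccccc2)(c2ccccc2)C(C)(C)C)[C@@H]1CO
F3 | step 11 | aldehyde from F2 (CHO in place of CH2OH) | C=CC(=C)CCC1=C(C)CC[C@@H]([C@@H](C)CC/C=C(\C)CO[Si](c2ccccc2)(c2ccccc2)C(C)(C)C)[C@@H]1C=O
F4 | step 11 | nitro alcohol from F3 and nitromethane (carbinol configuration not controlled) | C=CC(=C)CCC1=C(C)CC[C@@H]([C@@H](C)CC/C=C(\C)CO[Si](c2ccccc2)(c2ccccc2)C(C)(C)C)[C@@H]1C(O)C[N+](=O)[O-]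
F5 | step 11 | (E)-2-nitrovinyl compound from F4 | C=CC(=C)CCC1=C(C)CC[C@@H]([C@@H](C)CC/C=C(\C)CO[Si](c2ccccc2)(c2ccccc2)C(C)(C)C)[C@@H]1/C=C/[N+](=O)[O-]
F6 | step 11 | nitro cycloadduct: ring B as in 18, six-membered nitrocyclohexene in place of ring C (nitro-bearing carbon not assigned, destroyed in the next step) | O=[N+]([O-])C1CC=C2CCC3=C(C)CC[C@@H]([C@@H](C)CC/C=C(\C)CO[Si](c4ccccc4)(c4ccccc4)C(C)(C)C)[C@@H]3[C@@H]1C2
F7 | step 11 | bridged cyclohexenone from F6, the lower ring homologue of 18 | O=C1CC=C2CCC3=C(C)CC[C@@H]([C@@H](C)CC/C=C(\C)CO[Si](c4ccccc4)(c4ccccc4)C(C)(C)C)[C@@H]3[C@@H]1C2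
F8 | step 9 | acetoacetate (3-oxobutanoate) ester of 12 | C[C@@]1(OC(=O)CC(C)=O)CC[C@@H]([C@@H](C)CC/C=C(\C)CO[Si](c2ccccc2)(c2ccccc2)C(C)(C)C)C=C1CCC(=C)C=C
F9 | step 9 | β-keto acid from Carroll rearrangement of F8 (α-carbon not assigned, lost on decarboxylation) | C=CC(=C)CCC1=C(C)CC[C@@H]([C@@H](C)CC/C=C(\C)CO[Si](c2ccccc2)(c2ccccc2)C(C)(C)C)[C@@H]1C(C(C)=O)C(=O)O
F10 | step 8 | (1S,4S)-epimer of 12, OH cis to SC | C[C@]1(O)CC[C@@H]([C@@H](C)CC/C=C(\C)CO[Si](c2ccccc2)(c2ccccc2)C(C)(C)C)C=C1CCC(=C)C=C
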